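The data were generated by integration from invented constants; scatter was added.

Over the first 6.0 h of a portioned run, the substrate meets the first portion of coupling partner and no later one.

common to all: substrate 30 mM
- maple: coupling partner 38 mM (in portions, 3); capture agent 9 mM; run made earlier; portions every 6.0 h
- cedar: coupling partner 150 mM (in portions, 3); capture agent 9 mM; run made earlier; portions every 6.0 h
- summer: coupling partner 75.0 mM (in portions, 3); capture agent 9.00 mM; the portions of coupling partner follow each other after 6.0 h, the first at the start; time 4.0 d
- noon: coupling partner 75.0 mM; capture agent 9.00 mM; everything together at the start; time 4.0 d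

| run | time / d | target / % | substrate / % |
|---|---|---|---|
| maple | 0.208 | 11.5 | 57.0 |
| maple | 0.333 | 18.5 | 41.5 |
| maple | 0.417 | 22.9 | 34.0 |
| maple | 0.625 | 31.4 | 22.0 |
| maple | 1.04 | 43.3 | 11.4 |
| maple | 1.67 | 50.6 | 4.8 |
| maple | 2.50 | 54.2 | 1.7 |
| cedar | 0.125 | 28.4 | 52.3 |
| cedar | 0.333 | 53.4 | 17.0 |
| cedar | 0.625 | 66.0 | 2.2 |
| cedar | 1.04 | 68.8 | 0.4 |
| cedar | 1.67 | 69.6 | 0 |
| cedar | 2.08 | 69.2 | 0 |
| cedar | 2.50 | 69.1 | 0 |

(readings scatter by 0.3 percentage points)

- the numbers in the tables scatter with a standard deviation of 0.3 percentage points
- steps that have been proposed: substrate <-> intermediate A; substrate -> intermediate B; substrate + coupling partner -> target; coupling partner + intermediate B -> side product; capture agent + intermediate A -> trapped intermediate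

1. which one finishes higher in amount of target, in percent of the substrate charged ("neither" within 2 percentage points) (summer / noon / neither)
2. amount of target at the end, in percent of the substrate charged, summer
3. amount of target at the end, in percent of the substrate charged, noon

The bench rule counts equivalents of coupling partner to substrate. Summer and noon both carry 2.50, so the rule calls them level. But it assumes the charge is present while the substrate reacts, and a ratio of the interval to the substrate's half-life, read from each run's first reading, shows where that stops:

maple: half-life 6.16 h, interval over half-life 0.975
cedar: half-life 3.21 h, interval over half-life 1.87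

In cedar the interval exceeds the half-life; in maple the two are about equal. So the first-portion concentration c(partner) serves here as a rough index of the early dose, though it does not stay constant: the portion is consumed and later portions add to it. My own reckoning takes the competing losses as independent of partner, which makes the missing yield go roughly as 1/c(partner). Maple and cedar differ in nothing else, so the two ends can be joined, with maple's last reading taken as it stands although 1.7 % substrate remains:

D = (Y cedar − Y maple) / (1/12.7 mM − 1/50.0 mM) = 2.53 mM

This D is the dose cost, the fraction of yield given up per unit of reciprocal first-portion concentration. Counted from cedar's 69.1 %: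

summer, first portion 25.0 mM: 64.0 %
noon, whole charge at once, beyond cedar and so an extrapolation: 70.8 %

Noon should finish higher.

The forecast puts summer at 64.5 % (61.5 % to 67 %) and noon at 69.5 % (67 % to 72 %), so noon wins, on the ground that “Noon has high partner from the start”. The flask gives summer 62.3 % and noon 71.4 %.

    substrate ⇌ intermediate A (K = 0.350, k = 2.60 × 10⁻⁵ s⁻¹)
    substrate → intermediate B (k = 3.30 × 10⁻⁶ s⁻¹)
    substrate + coupling partner → target (k = 7.90 × 10⁻⁴ M⁻¹ s⁻¹)
    coupling partner + intermediate B → side product (k = 5.90 × 10⁻⁴ M⁻¹ s⁻¹)
    capture agent + intermediate A → trapped intermediate (k = 0.0300 M⁻¹ s⁻¹)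

Noon's lead of 9.1 percentage points has the way the coupling partner goes in as its main reason: given in portions, the same charge takes noon from 71.4 % to 62.3 %. The dose cost reckons that lead at 6.7 points, charging summer 10.1 % of yield and noon 3.37 %. In the neighbour flask, summer's recipe with 45 mM of coupling partner, the first portion is 15.0 mM, the dose cost gives 57.3 %, and the flask holds 58.2 % of target at 4.00 d.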